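With the cyclohexane numbered C1 (Et), C2 (Me), C3 (Ar), C4 (Me), C5 (Ar), C6 (spiro), Ar being 2,4,5-trimethoxyphenyl, the route cuts C1–C2 and C5–C6. Two features are exploited: C6 is the para carbon of a 2,5-dimethoxyphenol frozen as the spirodienone ring, and the groups on C3, C4 and C5 are all equatorial, so C3=C4 may stay unsaturated during ring formation and be reduced last. In one acid-catalysed operation a para-quinone methide (C1, C6) and a (1E,3Z)-1,3-diarylpentadiene (C2–C5) should give the spirocyclohexene with both bonds and the C1, C2, C5 and C6 stereocentres in place. The precursors are a racemic para-hydroxybenzylic alcohol and that diene.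

Key step: step 6

Assumption: the sense of induction of the chiral phosphoric acid in step 6 cannot be predicted for a new reaction; the enantiomer of the acid that gives the drawn series would be chosen by trial.

Step 1
Reactants: 1 2,4,5-trimethoxybenzaldehyde; 2 pentan-3-one
Product: 4 (1E)-2-methyl-1-(2,4,5-trimethoxyphenyl)pent-1-en-3-one, via aldol adduct 3 (not isolated)
Conditions: 2 (5 equiv), NaOH, EtOH–H2O, 60 °C
Reagents that add atoms: none
Why: Claisen–Schmidt (crossed aldol) condensation: the aldehyde cannot enolise, the excess of the symmetrical ketone suppresses double condensation, and dehydration of 3 under equilibrating conditions should leave the aryl group trans to the carbonyl (E).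

Step 2
Reactants: 4 (1E)-2-methyl-1-(2,4,5-trimethoxyphenyl)pent-1-en-3-one
Product: 6 (1E,3Z)-2-methyl-1-(2,4,5-trimethoxyphenyl)penta-1,3-dien-3-yl trifluoromethanesulfonate, via potassium enolate 5 (not isolated)
Conditions: KN(SiMe3)2, THF, −78 °C; PhNTf2, −78 → 0 °C
Reagents that add atoms: N-phenylbis(trifluoromethanesulfonimide), PhNTf2, O=S(=O)(N(c1ccccc1)S(=O)(=O)C(F)(F)F)C(F)(F)F
Why: Kinetic α′-deprotonation of an ethyl ketone whose other substituent is a bulky, α-branched alkenyl group should give the Z(O)-enolate (methyl cis to oxygen, as with ethyl aryl ketones), and O-sulfonylation (enol triflate formation) freezes that geometry as the 3Z alkene.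

Step 3
Reactants: 6 (1E,3Z)-2-methyl-1-(2,4,5-trimethoxyphenyl)penta-1,3-dien-3-yl trifluoromethanesulfonate; 7 2,4,5-trimethoxyphenylboronic acid
Product: 8 (1E,3Z)-2-methyl-1,3-bis(2,4,5-trimethoxyphenyl)penta-1,3-diene
Conditions: Pd(OAc)2 (5 mol %), SPhos (10 mol %), K3PO4, THF–H2O, 40 °C
Reagents that add atoms: none
Why: Suzuki–Miyaura coupling of an alkenyl triflate proceeds with retention of alkene geometry, and the electron-rich biarylphosphine should let the hindered dienyl triflate couple at a temperature low enough to limit protodeboronation of the ortho-methoxy boronic acid.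

Step 4
Reactants: 9 2,5-dimethoxyphenol; 10 propanoyl chloride
Product: 11 1-(4-hydroxy-2,5-dimethoxyphenyl)propan-1-one
Conditions: TfOH (neat), 0 °C → rt
Reagents that add atoms: none
Why: Friedel–Crafts acylation (any O-acylation converges through the acid-promoted Fries pathway): C4 is para to the hydroxyl and ortho to the 5-methoxy group and is the only doubly activated position not flanked by two substituents, and the ketone product is deactivated toward a second acylation.

Step 5
Reactants: 11 1-(4-hydroxy-2,5-dimethoxyphenyl)propan-1-one
Product: 12 4-(1-hydroxypropyl)-2,5-dimethoxyphenol (racemic)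
Conditions: NaBH4, MeOH–THF, 0 °C → rt; pH 7 buffer work-up
Reagents that add atoms: none
Why: Borohydride reduction of a para-hydroxyaryl ketone, as routinely done for acetovanillone-type ketones; the carbinol centre is racemic, which is immaterial because it is planarised on ionisation, and the buffered work-up avoids premature quinone methide formation.

Step 6
Reactants: 8 (1E,3Z)-2-methyl-1,3-bis(2,4,5-trimethoxyphenyl)penta-1,3-diene; 12 4-(1-hydroxypropyl)-2,5-dimethoxyphenol
Product: 15 (6S,7R,10S,11R)-11-ethyl-1,4-dimethoxy-8,10-dimethyl-7,9-bis(2,4,5-trimethoxyphenyl)spiro[5.5]undeca-1,4,8-trien-3-one (3,4-didehydro-tatanan B), via quinone methide 13 (not isolated), via allyl cation 14 (not isolated)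
Conditions: TRIP [3,3′-bis(2,4,6-triisopropylphenyl)-1,1′-binaphthyl-2,2′-diyl hydrogen phosphate] (10 mol %, the enantiomer that gives 15 as drawn), 4 Å MS, PhMe, −20 °C → rt, 12 added slowly to 8 (1.5 equiv)
Reagents that add atoms: none
Why: Proposed new method: the phosphoric acid dehydrates 12 to quinone methide 13 and activates it by hydrogen bonding; the CH(Me) terminus of 8 adds to the exocyclic carbon (C1–C2), the only regiochemistry that leaves a cation stabilised by both trimethoxyphenyl rings (14), and the rearomatised phenol then attacks the distal allyl terminus through its para carbon (C5–C6) with loss of the phenolic proton to the phosphate. The closest known reaction types are phosphoric-acid-catalysed 1,6-additions and formal cycloadditions of in situ para-quinone methides with electron-rich alkenes, and dearomative ipso-Friedel–Crafts spirocyclisations of para-substituted phenols by stabilised cations. The cyclohexene is closed in a 6-endo-trig sense on the allyl cation (C3=C4 ends up endocyclic); attack at the proximal terminus would need a four-membered ring and attack through an ortho carbon a seven-membered ring or a quaternary indane centre, so the para carbon, the position most activated by the hydroxyl group, should be selected. C1 and C2 are set in the first bond, the chiral phosphate choosing the face of 13 (absolute configuration) and a compact approach, in which the ethyl group and the unsubstituted CH edge of 13 lie over the diene while its methoxy-bearing edge points away, giving the cis ethyl/methyl pair; the E propylidene geometry of 13 (ethyl anti to the ring methoxy) and the outward-pointing methyl of the 3Z diene secure this. C5 is set by the retained E geometry of the ArCH terminus in a chair-like closure that places the C5 aryl pseudo-equatorial and cis to the C2 methyl, and C6 by the phenol rotamer that turns its H-bearing edge, not its methoxy-bearing edge, toward the syn-axial C2 methyl. The step also needs chemoselection against tautomerisation and self-condensation of 13, which slow addition of 12 to an excess of the more nucleophilic diene should provide.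

Step 7
Reactants: 15 3,4-didehydro-tatanan B
Product: 17 tatanan B, (6S,7R,8S,9S,10R,11R)-7-ethyl-1,4-dimethoxy-8,10-dimethyl-9,11-bis(2,4,5-trimethoxyphenyl)spiro[5.5]undeca-1,4-dien-3-one, via benzylic cation 16 (not isolated)
Conditions: Et3SiH (5 equiv), CF3CO2H (10 equiv), CH2Cl2, −20 → 0 °C
Reagents that add atoms: none
Why: Ionic hydrogenation of an electron-rich tetrasubstituted styrene: reversible protonation at C4 should funnel material through cation 16 with the C4 methyl equatorial (trans to the C5 aryl and clear of the axial C2 methyl), and the silane then delivers hydride axially to C3 from the face opposite the axial C2 methyl, leaving the C3 aryl equatorial, while the vinylogous-ester dienone is not a hydride acceptor under these conditions.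

Compound list
1 | 2,4,5-trimethoxybenzaldehyde | COc1cc(OC)c(C=O)cc1OC | starting material
2 | pentan-3-one | CCC(=O)CC | starting material
3 | 1-hydroxy-2-methyl-1-(2,4,5-trimethoxyphenyl)pentan-3-one (aldol adduct, diastereomer mixture, not isolated) | CCC(=O)C(C)C(O)c1cc(OC)c(OC)cc1OC | intermediate
4 | (1E)-2-methyl-1-(2,4,5-trimethoxyphenyl)pent-1-en-3-one | CCC(=O)/C(C)=C/c1cc(OC)c(OC)cc1OC | intermediate
5 | potassium (1E,3Z)-2-methyl-1-(2,4,5-trimethoxyphenyl)penta-1,3-dien-3-olate (not isolated) | C/C=C(/C(C)=C/c1cc(OC)c(OC)cc1OC)[O-].[K+] | intermediate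
6 | (1E,3Z)-2-methyl-1-(2,4,5-trimethoxyphenyl)penta-1,3-dien-3-yl trifluoromethanesulfonate | C/C=C(/C(C)=C/c1cc(OC)c(OC)cc1OC)OS(=O)(=O)C(F)(F)F | intermediate
7 | 2,4,5-trimethoxyphenylboronic acid | COc1cc(OC)c(B(O)O)cc1OC | starting material
8 | (1E,3Z)-2-methyl-1,3-bis(2,4,5-trimethoxyphenyl)penta-1,3-diene | C/C=C(/C(C)=C/c1cc(OC)c(OC)cc1OC)c1cc(OC)c(OC)cc1OC | intermediate
9 | 2,5-dimethoxyphenol | COc1ccc(OC)c(O)c1 | starting material
10 | propanoyl chloride | CCC(=O)Cl | starting material
11 | 1-(4-hydroxy-2,5-dimethoxyphenyl)propan-1-one | CCC(=O)c1cc(OC)c(O)cc1OC | intermediate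
12 | 4-(1-hydroxypropyl)-2,5-dimethoxyphenol (racemic) | CCC(O)c1cc(OC)c(O)cc1OC | intermediate
13 | (4E)-2,5-dimethoxy-4-propylidenecyclohexa-2,5-dien-1-one (quinone methide, ethyl anti to the 5-methoxy group, not isolated) | CC/C=C1\C=C(OC)C(=O)C=C1OC | intermediate
14 | (4S,5R)-5-(4-hydroxy-2,5-dimethoxyphenyl)-2,4-dimethyl-1,3-bis(2,4,5-trimethoxyphenyl)hept-2-en-1-ylium (1,3-diarylallyl cation as its phosphate ion pair, one resonance form drawn, not isolated) | CC[C@@H](c1cc(OC)c(O)cc1OC)[C@H](C)/C(c1cc(OC)c(OC)cc1OC)=C(/C)[CH+]c1cc(OC)c(OC)cc1OC | intermediate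
15 | (6S,7R,10S,11R)-11-ethyl-1,4-dimethoxy-8,10-dimethyl-7,9-bis(2,4,5-trimethoxyphenyl)spiro[5.5]undeca-1,4,8-trien-3-one (3,4-didehydro-tatanan B; ethyl, C2 methyl and C5 aryl on one face) | CC[C@@H]1[C@H](C)C(c2cc(OC)c(OC)cc2OC)=C(C)[C@H](c2cc(OC)c(OC)cc2OC)[C@]12C=C(OC)C(=O)C=C2OC | intermediate
16 | tertiary C3 benzylic cation of 17 (trifluoroacetate ion pair; C1, C2, C4, C5 and C6 configured as in 17, not isolated) | CC[C@@H]1[C@H](C)[C+](c2cc(OC)c(OC)cc2OC)[C@@H](C)[C@H](c2cc(OC)c(OC)cc2OC)[C@]12C=C(OC)C(=O)C=C2OC | intermediate
17 | tatanan B, (6S,7R,8S,9S,10R,11R)-7-ethyl-1,4-dimethoxy-8,10-dimethyl-9,11-bis(2,4,5-trimethoxyphenyl)spiro[5.5]undeca-1,4-dien-3-one | CC[C@@H]1[C@H](C)[C@H](c2cc(OC)c(OC)cc2OC)[C@@H](C)[C@H](c2cc(OC)c(OC)cc2OC)[C@]12C=C(OC)C(=O)C=C2OC | target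

Total step count: 7 (steps 1–3 diene, steps 4–5 phenol partner, step 6 annulation, step 7 reduction).
Longest linear sequence: 5 steps (1, 2, 3, 6, 7).

Steps most likely to fail

Step 6. The first bond may form through the wrong diene conformer or with poor facial control, the quinone methide may tautomerise and self-condense faster than it is intercepted, or the ion pair may collapse without control of the phenol rotamer, so that ring closure or the C1/C2/C6 configuration is lost. The fallback sets out from enone 4 and alcohol 12 and rejoins the route at 15, taking the same two bonds apart into known reactions. Enone 4 is converted (KN(SiMe3)2, Me3SiCl, THF, −78 °C) into the Z silyl dienol ether trimethyl{[(1E,3Z)-2-methyl-1-(2,4,5-trimethoxyphenyl)penta-1,3-dien-3-yl]oxy}silane F1. Acid-catalysed Mukaiyama-type 1,6-addition of F1 to the quinone methide generated from 12 (same chiral phosphoric acid, as whichever enantiomer gives the drawn configuration of F2; a known manifold for enantioselective additions to in situ para-quinone methides) forms C1–C2 and should give (1E,4S,5R)-5-(4-hydroxy-2,5-dimethoxyphenyl)-2,4-dimethyl-1-(2,4,5-trimethoxyphenyl)hept-1-en-3-one F2; diastereomers would be separated and the α-epimer recycled by base equilibration. Excess 2,4,5-trimethoxyphenyllithium F3 (from commercial 1-bromo-2,4,5-trimethoxybenzene and n-BuLi, THF, −78 °C) adds 1,2 to the ketone to give (1E,4S,5R)-5-(4-hydroxy-2,5-dimethoxyphenyl)-2,4-dimethyl-1,3-bis(2,4,5-trimethoxyphenyl)hept-1-en-3-ol F4 (C3 epimers, immaterial). Mild acid then ionises F4, and the phenol closes the ring through its para carbon by dearomative ipso-Friedel–Crafts allylic alkylation to give 15. Should enantiocontrol in the addition be inadequate, racemic 15 would be resolved by preparative chromatography on a chiral phase.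

Step 7. Hydride may be captured before the C4 epimers of the cation have equilibrated, configuration at C2 may erode through reversible proton loss from the cation toward C2, or acid may reopen the C5–C6 bond and the resulting cation be reduced irreversibly. The fallback sets out from 15 and arrives directly at 17 by hydrogen-atom-transfer hydrogenation (Mn(dpm)3 with dpm = dipivaloylmethanate, PhSiH3, t-BuOOH, i-PrOH, rt). This is a known radical alkene reduction that delivers hydrogen stepwise to C4 and then to the tertiary benzylic radical at C3, typically with thermodynamic stereoselection, and involves neither acid nor cation. No new compound is made (F0).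

Step 3. Protodeboronation of the electron-rich ortho-methoxy boronic acid may outrun transmetallation onto the hindered dienylpalladium intermediate. The fallback sets out from triflate 6 and rejoins at diene 8 by reversing the coupling polarity. Miyaura borylation of 6 (B2pin2, Pd(PPh3)2Cl2, PPh3, KOPh, PhMe, 50 °C) should give, with retention of geometry, 2-[(1E,3E)-2-methyl-1-(2,4,5-trimethoxyphenyl)penta-1,3-dien-3-yl]-4,4,5,5-tetramethyl-1,3,2-dioxaborolane F5 (same spatial arrangement as 6; the descriptor changes because boron ranks below carbon). Suzuki–Miyaura coupling of F5 with commercial 1-bromo-2,4,5-trimethoxybenzene (Pd(dppf)Cl2, K2CO3, dioxane–H2O, 70 °C) then gives 8; the aryl partner is now a bromide that cannot protodeboronate.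

Further compounds
F1 | step 6 | trimethyl{[(1E,3Z)-2-methyl-1-(2,4,5-trimethoxyphenyl)penta-1,3-dien-3-yl]oxy}silane | C/C=C(/C(C)=C/c1cc(OC)c(OC)cc1OC)O[Si](C)(C)C
F2 | step 6 | (1E,4S,5R)-5-(4-hydroxy-2,5-dimethoxyphenyl)-2,4-dimethyl-1-(2,4,5-trimethoxyphenyl)hept-1-en-3-one | CC[C@@H](c1cc(OC)c(O)cc1OC)[C@H](C)C(=O)/C(C)=C/c1cc(OC)c(OC)cc1OC
F3 | step 6 | 2,4,5-trimethoxyphenyllithium | [Li]c1cc(OC)c(OC)cc1OC
F4 | step 6 | (1E,4S,5R)-5-(4-hydroxy-2,5-dimethoxyphenyl)-2,4-dimethyl-1,3-bis(2,4,5-trimethoxyphenyl)hept-1-en-3-ol (C3 epimers) | CC[C@@H](c1cc(OC)c(O)cc1OC)[C@H](C)C(O)(c1cc(OC)c(OC)cc1OC)/C(C)=C/c1cc(OC)c(OC)cc1OC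
F0 | step 7 | none | none
F5 | step 3 | 2-[(1E,3E)-2-methyl-1-(2,4,5-trimethoxyphenyl)penta-1,3-dien-3-yl]-4,4,5,5-tetramethyl-1,3,2-dioxaborolane | C/C=C(/C(C)=C/c1cc(OC)c(OC)cc1OC)B1OC(C)(C)C(C)(C)O1
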